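**Retrosynthetic overview**
1. 13 ⇒ 8 + 2 × 11: both 2-pyranones are annulated last, in two directions, by γ-acylation of a vinylogous ester dienolate followed by enol-lactonisation.
2. 8 ⇒ 6: the cyclobutane comes from a double ring contraction (6 → 5 → 4) of a 3,6-dibromo-1,2-dione. Two successive 1,2-shifts form the bond between the two quaternary carbons and turn the two ketone carbons into the carboxyl carbons that later become C-6 of the pyranones.
3. 6 ⇒ 4 ⇒ 2 + 3: the six-membered ring comes from the bis-silyl dienol ether of hexane-3,4-dione and maleic anhydride (source of the cis-diacid), followed by Br2 oxidation and bromination.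
4. Ring order: cyclohexene → cyclopentanone (in situ) → cyclobutane → two pyranones. Stereocontrol: cis-CO2H from maleic anhydride; C–Br centres from convex-face bromination; the stereospecific shifts carry this into the quaternary centres.

Assumption: the descriptors in the SMILES define a meso (achiral) compound, with both CO2H and both CH3 on one face and both pyranones on the other, so only relative configuration has to be controlled.

**Step 1**
Reactants: 1 hexane-3,4-dione
Product: 2 (2Z,4Z)-3,4-bis(trimethylsilyloxy)hexa-2,4-diene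
Conditions: TMSOTf (2.2 equiv), Et3N (2.6 equiv), Et2O, 0 °C → rt
Reagents that add atoms: trimethylsilyl trifluoromethanesulfonate, C[Si](C)(C)OS(=O)(=O)C(F)(F)F
Why: Soft double enolisation and O-silylation of the α-diketone (silyl enol ether formation) gives the thermodynamic Z,Z-diene with both methyls "outside", as the cycloaddition needs; no stereocentre is formed.

**Step 2**
Reactants: 2 (2Z,4Z)-3,4-bis(trimethylsilyloxy)hexa-2,4-diene; 3 maleic anhydride
Product: 4 all-cis (endo, meso) 4,7-dimethyl-5,6-bis(trimethylsilyloxy)-3a,4,7,7a-tetrahydro-2-benzofuran-1,3-dione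
Conditions: PhMe, 60 °C
Reagents that add atoms: none
Why: Diels–Alder reaction of an electron-rich 2,3-bis(silyloxy)diene with maleic anhydride; suprafacial addition to the cis-alkene fixes the cis relation of the two future CO2H carbons (C1/C2 of the target), and the CH(CH3) centres of the endo adduct are erased in step 3.

**Step 3**
Reactants: 4 all-cis Diels–Alder adduct
Product: 6 meso 3,6-dibromo-3,6-dimethyl-4,5-dioxocyclohexane-1,2-dicarboxylic acid, via dibromo-dione anhydride 5 (not isolated)
Conditions: Br2 (3.05 equiv), 2,6-lutidine (2.1 equiv), CH2Cl2, −78 → 0 °C; filter, evaporate; THF–H2O, 35 °C; dry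
Reagents that add atoms: bromine, BrBr; water, O
Why: Br2 first oxidises the ene-1,2-bis(silyl ether) to the 1,2-dione (known oxidation of acyloin bis-silyl ethers); the two diosphenol enols are then α-brominated under kinetic control (lutidine removes HBr) from the convex face of the cis-fused bicycle, anti to the anhydride ring, which sets both C–Br centres (Br trans, CH3 cis to the neighbouring carboxyl carbon); mild hydrolysis then opens the anhydride.

**Step 4**
Reactants: 6 meso 3,6-dibromo-3,6-dimethyl-4,5-dioxocyclohexane-1,2-dicarboxylic acid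
Product: 8 (1R,2S,3R,4S)-3,4-dimethyl-3,4-bis[(2,2,2-trifluoroethoxy)carbonyl]cyclobutane-1,2-dicarboxylic acid, via bromo-keto cyclopentane ester 7 (not isolated)
Conditions: CF3CH2ONa (4.5 equiv), CF3CH2OH, −20 °C → rt; 1 M HCl
Reagents that add atoms: sodium 2,2,2-trifluoroethoxide, [Na+].[O-]CC(F)(F)F
Why: Proposed new method: trifluoroethoxide adds to one C=O of the non-enolisable 1,2-dione and the hemiketal alkoxide pushes the neighbouring acyl carbon onto the anti-periplanar tertiary C–Br carbon with inversion (6 → 5, giving 7); the same addition and 1,2-shift at the remaining ketone moves the new quaternary carbon (retention) onto the second C–Br carbon (5 → 4), forming the bond between the two quaternary carbons, so each new ester ends on the face its bromine occupied (trans to the CO2H groups) and each CH3 stays cis to them, while the carboxylates cannot epimerise or promote HBr loss; the closest known reaction type is the quasi-Favorskii (semibenzilic) ring contraction of α-bromo ketones without enolisable α′-H (the two cyclopentanone → cyclobutane contractions of the cubane synthesis), which has not been shown as a one-pot double contraction of an α,α′-dibromo-1,2-diketone.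

**Step 5**
Reactants: 9 methyl acetoacetate
Product: 10 methyl 2-methyl-3-oxobutanoate (racemic)
Conditions: MeI (1.05 equiv), K2CO3, acetone, reflux
Reagents that add atoms: iodomethane, CI
Why: C-methylation of the β-keto ester enolate (SN2 alkylation); the stereocentre is lost in the next step.

**Step 6**
Reactants: 10 methyl 2-methyl-3-oxobutanoate
Product: 11 methyl (2E)-3-methoxy-2-methylbut-2-enoate
Conditions: HC(OMe)3, H2SO4 (cat.), MeOH, rt
Reagents that add atoms: trimethyl orthoformate, COC(OC)OC
Why: Acid-catalysed ketalisation and elimination with orthoformate (enol ether formation) gives the favoured E-enol ether (OMe trans to CO2Me), which places the γ-CH3 cis to the ester as the later lactonisation needs.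

**Step 7**
Reactants: 8 (1R,2S,3R,4S)-3,4-dimethyl-3,4-bis[(2,2,2-trifluoroethoxy)carbonyl]cyclobutane-1,2-dicarboxylic acid; 11 methyl (2E)-3-methoxy-2-methylbut-2-enoate
Product: 13 (1R,2S,3R,4S)-3,4-bis(4-methoxy-5-methyl-6-oxo-6H-pyran-2-yl)-3,4-dimethylcyclobutane-1,2-dicarboxylic acid, via bis(keto enoate) diacid 12 (not isolated)
Conditions: 11 (6.5 equiv), LDA (6.6 equiv), THF–DMPU, −78 °C; add 8 (inverse addition), −78 → −30 °C, then 20 °C; 1 M HCl
Reagents that add atoms: none
Why: Vinylogous Claisen condensation: the γ-lithiated dienolate of 11 acylates both activated trifluoroethyl esters while the CO2H groups sit as non-enolisable lithium carboxylates (C1/C2 cannot epimerise), and on warming each keto-enolate oxygen attacks its own cis-disposed methyl ester (enol-lactonisation) to close the 4-methoxy-3-methyl-2-pyranones; no stereocentre is touched.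

**Compound list**
1 | hexane-3,4-dione | CCC(=O)C(=O)CC | starting material
2 | (2Z,4Z)-3,4-bis(trimethylsilyloxy)hexa-2,4-diene | C/C=C(\O[Si](C)(C)C)/C(O[Si](C)(C)C)=C/C | intermediate
3 | maleic anhydride (furan-2,5-dione) | O=C1OC(=O)C=C1 | starting material
4 | all-cis (endo, meso) 4,7-dimethyl-5,6-bis(trimethylsilyloxy)-3a,4,7,7a-tetrahydro-2-benzofuran-1,3-dione; both CH3 on the face of the anhydride ring | O=C1OC(=O)[C@@H]2[C@H]1[C@H](C)C(O[Si](C)(C)C)=C(O[Si](C)(C)C)[C@@H]2C | intermediate
5 | meso 4,7-dibromo-4,7-dimethyl-3a,4,7,7a-tetrahydro-2-benzofuran-1,3,5,6-tetrone; both Br anti, both CH3 syn to the anhydride ring (not isolated) | O=C1OC(=O)[C@@H]2[C@H]1[C@@](C)(Br)C(=O)C(=O)[C@@]2(C)Br | intermediate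
6 | meso 3,6-dibromo-3,6-dimethyl-4,5-dioxocyclohexane-1,2-dicarboxylic acid; CO2H cis, each Br trans and each CH3 cis to the neighbouring CO2H | OC(=O)[C@@H]1[C@H](C(=O)O)[C@@](C)(Br)C(=O)C(=O)[C@@]1(C)Br | intermediate
7 | racemic 5-bromo-3,5-dimethyl-4-oxo-3-[(2,2,2-trifluoroethoxy)carbonyl]cyclopentane-1,2-dicarboxylic acid; CO2H cis, both CH3 cis to them, Br and ester trans (not isolated; one enantiomer drawn) | OC(=O)[C@@H]1[C@H](C(=O)O)[C@@](C)(C(=O)OCC(F)(F)F)C(=O)[C@@]1(C)Br | intermediate
8 | (1R,2S,3R,4S)-3,4-dimethyl-3,4-bis[(2,2,2-trifluoroethoxy)carbonyl]cyclobutane-1,2-dicarboxylic acid (meso) | O=C(OCC(F)(F)F)[C@@]1(C)[C@H](C(=O)O)[C@H](C(=O)O)[C@@]1(C)C(=O)OCC(F)(F)F | intermediate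
9 | methyl acetoacetate (methyl 3-oxobutanoate) | CC(=O)CC(=O)OC | starting material
10 | methyl 2-methyl-3-oxobutanoate (racemic) | CC(=O)C(C)C(=O)OC | intermediate
11 | methyl (2E)-3-methoxy-2-methylbut-2-enoate | C/C(OC)=C(/C)C(=O)OC | intermediate
12 | (1R,2S,3R,4S)-3,4-bis[(3E)-3,5-dimethoxy-4-methyl-5-oxopent-3-enoyl]-3,4-dimethylcyclobutane-1,2-dicarboxylic acid (not isolated) | COC(=O)/C(C)=C(OC)\CC(=O)[C@@]1(C)[C@H](C(=O)O)[C@H](C(=O)O)[C@@]1(C)C(=O)C/C(OC)=C(/C)C(=O)OC | intermediate
13 | (1R,2S,3R,4S)-3,4-bis(4-methoxy-5-methyl-6-oxo-6H-pyran-2-yl)-3,4-dimethylcyclobutane-1,2-dicarboxylic acid (meso) | COc1cc([C@@]2(C)[C@H](C(=O)O)[C@H](C(=O)O)[C@@]2(C)c2cc(OC)c(C)c(=O)o2)oc(=O)c1C | target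

**Totals**
Total step count: 7. Longest linear sequence: 5 steps (1 → 2 → 3 → 4 → 7); steps 5 and 6 make the annulation partner.

**Steps most likely to fail, with fallbacks**

Step 4 (the proposed double ring contraction). The hemiketal alkoxide can instead close to an epoxy ether or undergo benzilic ester rearrangement, and the β-keto ester 7 can be cleaved by retro-Claisen. The fallback uses known chemistry and gives up the stereospecific shifts; it sets out from 4 and comes back at 13. Ozonolysis of the enediol bis-silyl ether (O3, CH2Cl2–MeOH, −78 °C; Me2S) and acidic methanolysis (MeOH, H2SO4, reflux) give meso tetramethyl hexane-2,3,4,5-tetracarboxylate F1. Kinetic double deprotonation at the two terminal CH(CH3) carbons (LDA, THF, −78 °C) and intramolecular oxidative coupling of the bis-enolate (CuBr2 or I2, −78 °C) close the four-membered ring and give, after separation from its diastereomers, tetramethyl (1R,2S,3R,4S)-1,2-dimethylcyclobutane-1,2,3,4-tetracarboxylate F2. Selective saponification of the two unhindered secondary esters (LiOH, 2.1 equiv, THF–H2O, 0 °C) gives (1R,2S,3R,4S)-3,4-bis(methoxycarbonyl)-3,4-dimethylcyclobutane-1,2-dicarboxylic acid F3, which is taken through the conditions of step 7 (longer at −20 °C for the less reactive methyl esters) to 13.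

Step 7 (double acylation and lactonisation). Two hindered neighbouring esters must both be acylated before a keto-enolate attacks the other ester intramolecularly, and the dilithium dicarboxylate may be poorly soluble. The fallback reverses the polarity so that the ring-forming step is not basic; it sets out from 8 and comes back at 13. tert-Butyl 2,2,2-trichloroacetimidate (BF3·OEt2 cat.) gives 1,2-di-tert-butyl 3,4-bis(2,2,2-trifluoroethyl) (1R,2S,3R,4S)-3,4-dimethylcyclobutane-1,2,3,4-tetracarboxylate F4. Me3SiCH2Li (THF, −78 °C) then MeOH converts the trifluoroethyl esters into methyl ketones, di-tert-butyl (1R,2S,3R,4S)-3,4-diacetyl-3,4-dimethylcyclobutane-1,2-dicarboxylate F5. LDA/TMSCl (internal quench, −78 °C) gives di-tert-butyl (1R,2S,3R,4S)-3,4-dimethyl-3,4-bis[1-(trimethylsilyloxy)ethenyl]cyclobutane-1,2-dicarboxylate F6. Effenberger pyranone synthesis with methylmalonyl dichloride (Et2O, −78 °C → rt) gives di-tert-butyl (1R,2S,3R,4S)-3,4-bis(4-hydroxy-5-methyl-6-oxo-6H-pyran-2-yl)-3,4-dimethylcyclobutane-1,2-dicarboxylate F7. O-Methylation (Me2SO4, K2CO3, acetone) gives di-tert-butyl (1R,2S,3R,4S)-3,4-bis(4-methoxy-5-methyl-6-oxo-6H-pyran-2-yl)-3,4-dimethylcyclobutane-1,2-dicarboxylate F8, and TFA/CH2Cl2 removes the tert-butyl esters to give 13.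

Step 3 (one-pot oxidation and double bromination). It must stay under kinetic control: HBr can equilibrate the tertiary α-bromo ketones to the unwanted epimers, and loss of HBr leads towards an aromatic catechol. The fallback separates oxidation from halogenation and brominates a preformed silyl dienol ether without acid; it sets out from 4 and comes back at 5. One equivalent of Br2 (CH2Cl2, −78 °C) gives meso 4,7-dimethyl-3a,4,7,7a-tetrahydro-2-benzofuran-1,3,5,6-tetrone F9. TMSOTf/Et3N converts it into cis-fused 4,7-dimethyl-5,6-bis(trimethylsilyloxy)-3a,7a-dihydro-2-benzofuran-1,3-dione F10. NBS (2.05 equiv, THF, −78 °C) brominates both enol ether termini from the convex face and gives 5, which is hydrolysed to 6 as in step 3.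

**Further compounds**
F1 | step 4 | meso tetramethyl hexane-2,3,4,5-tetracarboxylate (configuration as in 4) | COC(=O)[C@H](C)[C@H](C(=O)OC)[C@H](C(=O)OC)[C@H](C)C(=O)OC
F2 | step 4 | tetramethyl (1R,2S,3R,4S)-1,2-dimethylcyclobutane-1,2,3,4-tetracarboxylate | COC(=O)[C@@]1(C)[C@H](C(=O)OC)[C@H](C(=O)OC)[C@@]1(C)C(=O)OC
F3 | step 4 | (1R,2S,3R,4S)-3,4-bis(methoxycarbonyl)-3,4-dimethylcyclobutane-1,2-dicarboxylic acid | COC(=O)[C@@]1(C)[C@H](C(=O)O)[C@H](C(=O)O)[C@@]1(C)C(=O)OC
F4 | step 7 | 1,2-di-tert-butyl 3,4-bis(2,2,2-trifluoroethyl) (1R,2S,3R,4S)-3,4-dimethylcyclobutane-1,2,3,4-tetracarboxylate | O=C(OCC(F)(F)F)[C@@]1(C)[C@H](C(=O)OC(C)(C)C)[C@H](C(=O)OC(C)(C)C)[C@@]1(C)C(=O)OCC(F)(F)F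
F5 | step 7 | di-tert-butyl (1R,2S,3R,4S)-3,4-diacetyl-3,4-dimethylcyclobutane-1,2-dicarboxylate | CC(=O)[C@@]1(C)[C@H](C(=O)OC(C)(C)C)[C@H](C(=O)OC(C)(C)C)[C@@]1(C)C(C)=O
F6 | step 7 | di-tert-butyl (1R,2S,3R,4S)-3,4-dimethyl-3,4-bis[1-(trimethylsilyloxy)ethenyl]cyclobutane-1,2-dicarboxylate | C=C(O[Si](C)(C)C)[C@@]1(C)[C@H](C(=O)OC(C)(C)C)[C@H](C(=O)OC(C)(C)C)[C@@]1(C)C(=C)O[Si](C)(C)C
F7 | step 7 | di-tert-butyl (1R,2S,3R,4S)-3,4-bis(4-hydroxy-5-methyl-6-oxo-6H-pyran-2-yl)-3,4-dimethylcyclobutane-1,2-dicarboxylate | Oc1cc([C@@]2(C)[C@H](C(=O)OC(C)(C)C)[C@H](C(=O)OC(C)(C)C)[C@@]2(C)c2cc(O)c(C)c(=O)o2)oc(=O)c1C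
F8 | step 7 | di-tert-butyl (1R,2S,3R,4S)-3,4-bis(4-methoxy-5-methyl-6-oxo-6H-pyran-2-yl)-3,4-dimethylcyclobutane-1,2-dicarboxylate | COc1cc([C@@]2(C)[C@H](C(=O)OC(C)(C)C)[C@H](C(=O)OC(C)(C)C)[C@@]2(C)c2cc(OC)c(C)c(=O)o2)oc(=O)c1C
F9 | step 3 | meso 4,7-dimethyl-3a,4,7,7a-tetrahydro-2-benzofuran-1,3,5,6-tetrone | O=C1OC(=O)[C@@H]2[C@H]1[C@H](C)C(=O)C(=O)[C@@H]2C
F10 | step 3 | cis-fused 4,7-dimethyl-5,6-bis(trimethylsilyloxy)-3a,7a-dihydro-2-benzofuran-1,3-dione | O=C1OC(=O)[C@@H]2[C@H]1C(C)=C(O[Si](C)(C)C)C(O[Si](C)(C)C)=C2C
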